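The target in this flask shares its starting material with a side product, and the row asks how the product divides between the two.

    starting material + partner ⇌ target (K1 = 61.3 L mol⁻¹, k1 = 2.09 L mol⁻¹ h⁻¹)
    starting material → side product (k2 = 0.0306 h⁻¹)
    starting material + target ⇌ idle adduct, settled at all times (K3 = 18.9 L mol⁻¹)

| flask | starting material | partner | time |
|---|---|---|---|
| Tuesday's | 0.050 M | 0.0400 M | 2.5 h |
| Thursday's | 0.050 M | 0.0800 M | 2.5 h |
| Friday's | 0.050 M | 0.150 M | 2.5 h |
| Wednesday's | 0.050 M | 0.300 M | 2.5 h |

- percentages count the starting material that a species holds: one idle adduct counts as two
- target is meant together with its idle adduct
- in an amount of target, one idle adduct counts as one target
- "hardly changes" means that all values lie within two and a half points (for a concentration: within two and a half percent of the largest)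
- run time (Tuesday's): 2.5 h

* share of target in all that became target or side product for Tuesday's, Thursday's, Friday's, Wednesday's, in this order
* how that number moves from the first to the last of them (rises all the way / rises, then falls / falls, then rises / falls all the way / hardly changes)

Divide the forward rate to target by the rate to side product. Both carry the same free [starting material], so that factor cancels, and the idle adduct, which ties up starting material, drops out of this ratio with it. At Tuesday's charge 2.73 is the route ratio: the forward rate constant to target times [partner], over the rate constant to side product, the selectivity factor of this flask. The share of target is then ratio/(1+ratio).

You can solve two extreme versions of Tuesday's flask in your head. In the first, partner is never used up, the ratio stays put, and the share is 73.2%. In the second, [starting material] stays at its charge, so [partner] decays pseudo-first-order to 77.0% of its charge by the end. Hold that end value from the first moment and the ratio is 2.10, the share 67.8%. The real flask starts on the first version and slides towards the second. Both versions drop the way back from target, which pulls the share down. I commit to the middle, 70.5%. The ratio grows in step with [partner], so I expect the row to rise all the way.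

The forecast gives 77%, 86.5%, 92%, 95.7%, and rises all the way, holding that “the share climbs steadily with diminishing gains”. Its Tuesday's figure stands higher than the share of my first extreme version, so we differ there.

The flasks give 70.5%, 82.8%, 90.2%, 94.9%: rises all the way. In Tuesday's flask the use of starting material by the forward step to target and by the step to side product stands at 2.7 to one just after the start, and with partner down to 81% of its charge at the end the route ratio is 2.21, while target, bound form counted, and side product stand at 2.39 to one. Wednesday's flask starts at a route ratio of 20.5, or 95.3%; reckoned with [partner] lowered by the full charge of starting material, the ratio is 17.1, or 94.5%, and between these two figures the flask gives 94.9%.

(All constants are those of an exercise; no experiment stands behind them.)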